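**Retrosynthetic overview**
1. The second naphthalene ring is formed first: amide 1 and methallyl bromide 2 give (through 3 and 4) the ortho-methallyl benzamide 5, which closes between the amide carbon and the allyl terminus to naphtholate 6, methylated in the same pot to 7.
2. para-Bromination of 7 gives the naphthyl bromide 8.
3. Key disconnection C1–C8a, made in the same palladium cycle as C4–C4a: iodoarene 9 is ortho-alkylated by the (R)-aziridine 10 (source of C3), and its iodide carbon is then joined to the acetyl anion equivalent 11 (a 1-ethoxyvinyl stannane), giving 12.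
4. The nitrogen ring is formed second: acid unmasks amino ketone 13, whose C1=N condensation gives 14. A Bischler–Napieralski closure is avoided because it would go para to the methoxy group.
5. The biaryl bond C7–C1′ is made last: Negishi coupling of 8 (through 15 and 16) with 14 gives the target 17.

Assumption: the SMILES fixes only C3 (R) and gives no descriptor for the biaryl axis, so the (3R) compound is taken as the target whatever the axial configuration; the last step gives both atropo-diastereomers, separable by chromatography if one is wanted.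

**Step 1**
Reactants: 1 N,N-diethyl-2-methoxybenzamide; 2 3-bromo-2-methylprop-1-ene
Product: 5 N,N-diethyl-2-methoxy-6-(2-methylprop-2-en-1-yl)benzamide, via aryllithium 3 (not isolated), via arylmagnesium bromide 4 (not isolated)
Conditions: s-BuLi (1.1 equiv), TMEDA, THF, −78 °C; MgBr2·OEt2 (1.3 equiv), −78 → 0 °C; 2 (1.5 equiv), −78 °C → rt
Reagents that add atoms: none
Why: Directed ortho-metalation, in which the tertiary amide outranks the methoxy group so that C6 is lithiated; transmetalation to magnesium gives a soft aryl nucleophile that is allylated cleanly by the symmetrical methallyl bromide, and no stereocentre is formed.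

**Step 2**
Reactants: 5 N,N-diethyl-2-methoxy-6-(2-methylprop-2-en-1-yl)benzamide
Product: 7 1,8-dimethoxy-3-methylnaphthalene, via lithium naphtholate 6 (not isolated)
Conditions: MeLi (1.5 equiv), THF, −78 → 0 °C; then MeI (5 equiv), DMPU, 0 → 40 °C
Reagents that add atoms: iodomethane, CI
Why: Snieckus-type anionic benzannulation of an ortho-allyl benzamide: MeLi removes the benzylic/allylic proton, the allyl terminus attacks the amide carbonyl, loss of diethylamide and aromatisation give the naphtholate, which is O-methylated in the same pot (Williamson etherification in a dipolar co-solvent).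

**Step 3**
Reactants: 7 1,8-dimethoxy-3-methylnaphthalene
Product: 8 1-bromo-4,5-dimethoxy-2-methylnaphthalene
Conditions: NBS (1.0 equiv), MeCN, 0 °C → rt, dark
Reagents that add atoms: N-bromosuccinimide, O=C1CCC(=O)N1Br
Why: Electrophilic aromatic bromination at the most activated α-position, which is para to a methoxy group and ortho to the methyl group, whereas the other para site (C5 of 7) lacks the methyl activation.

**Step 4**
Reactants: 9 1-chloro-3-iodo-2-methoxybenzene; 10 tert-butyl (2R)-2-methylaziridine-1-carboxylate; 11 tributyl(1-ethoxyethenyl)stannane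
Product: 14 (3R)-7-chloro-8-methoxy-1,3-dimethyl-3,4-dihydroisoquinoline, via enol ether carbamate 12 (not isolated), via amino ketone 13 (not isolated)
Conditions: Pd(OAc)2 (10 mol %), tri(2-furyl)phosphine (25 mol %), norbornene (1.0 equiv), K2CO3 (1.0 equiv), 10 (2.0 equiv), 11 (1.3 equiv), MeCN, 80 °C; then 3 M aq. HCl, 50 °C; then aq. NaOH to pH 11, rt
Reagents that add atoms: none
Why: Proposed new method: a Catellani reaction terminated by an acetyl anion equivalent — zerovalent palladium inserts into the C–I bond (C–Cl is inert with this ligand), norbornene insertion and ortho C–H palladation give the aryl-norbornyl palladacycle of divalent palladium, which opens the aziridine by SN2 attack at its unsubstituted CH2 (tetravalent palladium, then aryl–alkyl reductive elimination; the stereocentre of 10 is not touched, so C3 stays R), norbornene is extruded, and the resulting di-ortho-substituted aryl–palladium iodide (electrophilic carbon) is joined by Stille transmetalation and reductive elimination to the nucleophilic α-alkoxyvinyl carbon of 11; K2CO3 only relays the C–H proton to nitrogen, and aqueous acid then hydrolyses the enol ether and removes Boc so that on basification the amine condenses with the ketone to the six-membered cyclic imine; closest known reaction types are Catellani ortho-alkylation with aziridines terminated by Heck/aza-Michael steps (tetrahydroisoquinoline synthesis), Suzuki-terminated Catellani reactions, and Stille acetylation of aryl iodides with 1-ethoxyvinyl stannanes.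

**Step 5**
Reactants: 8 1-bromo-4,5-dimethoxy-2-methylnaphthalene; 14 (3R)-7-chloro-8-methoxy-1,3-dimethyl-3,4-dihydroisoquinoline
Product: 17 (3R)-7-(4,5-dimethoxy-2-methylnaphthalen-1-yl)-8-methoxy-1,3-dimethyl-3,4-dihydroisoquinoline, via naphthyllithium 15 (not isolated), via naphthylzinc chloride 16 (not isolated)
Conditions: 8 (1.5 equiv), n-BuLi (1.5 equiv), THF, −78 °C; ZnCl2 (1.6 equiv), −78 °C → rt; then 14 (1.0 equiv), Pd2(dba)3 (2 mol %), RuPhos (2-dicyclohexylphosphino-2′,6′-diisopropoxybiphenyl, 8 mol %), THF/NMP, 70 °C
Reagents that add atoms: none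
Why: Negishi coupling, in which the bulky dialkylbiarylphosphine lets zerovalent palladium insert into the ortho-methoxy aryl chloride and tolerates the tri-ortho-substituted biaryl, while the arylzinc neither adds to the ketimine nor epimerises C3; the axis forms as a pair of atropo-diastereomers.

**Compound list**
1 | N,N-diethyl-2-methoxybenzamide | CCN(CC)C(=O)c1ccccc1OC | starting material
2 | 3-bromo-2-methylprop-1-ene (methallyl bromide) | CC(=C)CBr | starting material
3 | [2-(diethylcarbamoyl)-3-methoxyphenyl]lithium | CCN(CC)C(=O)c1c([Li])cccc1OC | intermediate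
4 | bromo[2-(diethylcarbamoyl)-3-methoxyphenyl]magnesium | CCN(CC)C(=O)c1c([Mg]Br)cccc1OC | intermediate
5 | N,N-diethyl-2-methoxy-6-(2-methylprop-2-en-1-yl)benzamide | CCN(CC)C(=O)c1c(CC(C)=C)cccc1OC | intermediate
6 | lithium 8-methoxy-3-methylnaphthalen-1-olate | [Li+].[O-]c1cc(C)cc2cccc(OC)c12 | intermediate
7 | 1,8-dimethoxy-3-methylnaphthalene | COc1cc(C)cc2cccc(OC)c12 | intermediate
8 | 1-bromo-4,5-dimethoxy-2-methylnaphthalene | COc1cc(C)c(Br)c2cccc(OC)c12 | intermediate
9 | 1-chloro-3-iodo-2-methoxybenzene | COc1c(Cl)cccc1I | starting material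
10 | tert-butyl (2R)-2-methylaziridine-1-carboxylate | C[C@@H]1CN1C(=O)OC(C)(C)C | starting material
11 | tributyl(1-ethoxyethenyl)stannane | CCCC[Sn](CCCC)(CCCC)C(=C)OCC | starting material
12 | tert-butyl N-[(2R)-1-[4-chloro-2-(1-ethoxyethenyl)-3-methoxyphenyl]propan-2-yl]carbamate | CCOC(=C)c1c(OC)c(Cl)ccc1C[C@@H](C)NC(=O)OC(C)(C)C | intermediate
13 | 1-[6-[(2R)-2-aminopropyl]-3-chloro-2-methoxyphenyl]ethan-1-one | CC(=O)c1c(OC)c(Cl)ccc1C[C@@H](C)N | intermediate
14 | (3R)-7-chloro-8-methoxy-1,3-dimethyl-3,4-dihydroisoquinoline | COc1c(Cl)ccc2c1C(C)=N[C@H](C)C2 | intermediate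
15 | (4,5-dimethoxy-2-methylnaphthalen-1-yl)lithium | COc1cc(C)c([Li])c2cccc(OC)c12 | intermediate
16 | chloro(4,5-dimethoxy-2-methylnaphthalen-1-yl)zinc | COc1cc(C)c([Zn]Cl)c2cccc(OC)c12 | intermediate
17 | (3R)-7-(4,5-dimethoxy-2-methylnaphthalen-1-yl)-8-methoxy-1,3-dimethyl-3,4-dihydroisoquinoline | COc1c(-c2c(C)cc(OC)c3c(OC)cccc23)ccc2c1C(C)=N[C@H](C)C2 | target

**Totals**
Total steps: 5. Longest linear sequence: 4 (steps 1, 2, 3, 5).

**Steps most likely to fail**

Step 4. The stannane must intercept the aryl–palladium species only after norbornene extrusion; direct Stille coupling of 9, or C–N closure to an indoline, would compete. The fallback sets out from 10 and comes back at 12, making the same two bonds one after the other without norbornene. Commercial 4-bromo-1-chloro-2-methoxybenzene F1 is converted with Mg turnings in THF into bromo(4-chloro-3-methoxyphenyl)magnesium F2. This opens 10 at its CH2 terminus under CuI catalysis (THF, −30 °C → rt) to give tert-butyl N-[(2R)-1-(4-chloro-3-methoxyphenyl)propan-2-yl]carbamate F3, with the stereocentre untouched. s-BuLi/TMEDA (2.2 equiv, THF, −78 °C) metalates between the methoxy group and the side chain, both of which direct there, giving tert-butyl N-lithio-N-[(2R)-1-(4-chloro-2-lithio-3-methoxyphenyl)propan-2-yl]carbamate F4. I2 turns it into tert-butyl N-[(2R)-1-(4-chloro-2-iodo-3-methoxyphenyl)propan-2-yl]carbamate F5. An ordinary Stille coupling of F5 with 11 (Pd(PPh3)4, CuI cat., toluene, 100 °C) makes the same C1–C8a bond with the same acetyl anion equivalent and delivers 12, which is taken through the acid treatment of step 4 to 14.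

Step 5. The aryl chloride is hindered and electron-rich and sits next to a basic imine, and the di-ortho-substituted naphthylzinc transmetalates slowly. The fallback sets out from 14 and comes back at 17, exchanging the roles of the partners. Miyaura borylation of 14 (B2pin2, Pd(OAc)2, XPhos, KOAc, dioxane, 100 °C) gives (3R)-8-methoxy-1,3-dimethyl-7-(4,4,5,5-tetramethyl-1,3,2-dioxaborolan-2-yl)-3,4-dihydroisoquinoline F6, with boron on the less hindered ring. Suzuki–Miyaura coupling of F6 with bromide 8 (Pd(OAc)2, SPhos, K3PO4, toluene/H2O, 100 °C) gives 17.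

Step 3. Bromination could also go para to the other methoxy group. The fallback sets out from 5 and comes back at 8, using the free naphthol as the stronger director. 5 is cyclised with MeLi as in step 2, but the naphtholate 6 is quenched with aqueous NH4Cl to give 8-methoxy-3-methylnaphthalen-1-ol F7. NBS (MeCN, −20 °C) brominates para to the free hydroxyl to give 4-bromo-8-methoxy-3-methylnaphthalen-1-ol F8, and MeI/K2CO3 (acetone, reflux) gives 8.

**Further compounds**
F1 | step 4 | 4-bromo-1-chloro-2-methoxybenzene | COc1cc(Br)ccc1Cl
F2 | step 4 | bromo(4-chloro-3-methoxyphenyl)magnesium | COc1cc([Mg]Br)ccc1Cl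
F3 | step 4 | tert-butyl N-[(2R)-1-(4-chloro-3-methoxyphenyl)propan-2-yl]carbamate | COc1cc(C[C@@H](C)NC(=O)OC(C)(C)C)ccc1Cl
F4 | step 4 | tert-butyl N-lithio-N-[(2R)-1-(4-chloro-2-lithio-3-methoxyphenyl)propan-2-yl]carbamate | COc1c(Cl)ccc(C[C@@H](C)N([Li])C(=O)OC(C)(C)C)c1[Li]
F5 | step 4 | tert-butyl N-[(2R)-1-(4-chloro-2-iodo-3-methoxyphenyl)propan-2-yl]carbamate | COc1c(Cl)ccc(C[C@@H](C)NC(=O)OC(C)(C)C)c1I
F6 | step 5 | (3R)-8-methoxy-1,3-dimethyl-7-(4,4,5,5-tetramethyl-1,3,2-dioxaborolan-2-yl)-3,4-dihydroisoquinoline | COc1c(B2OC(C)(C)C(C)(C)O2)ccc2c1C(C)=N[C@H](C)C2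
F7 | step 3 | 8-methoxy-3-methylnaphthalen-1-ol | COc1cccc2cc(C)cc(O)c12
F8 | step 3 | 4-bromo-8-methoxy-3-methylnaphthalen-1-ol | COc1cccc2c(Br)c(C)cc(O)c12
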